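The route disconnects C4–H and the C5–O bond of the oxolane ring (O1, C2, C3, C4, C5) back to a C4=C5 methylene group beside the C7' carbinol. The key step exploits the 1,3-dioxygenated unit C7'(O)–C4–C5(O), in which the C7' oxygen and the C3 branch on C4 are syn: a dimethylsilyl hydride tethered to the C7' oxygen adds across C4=C5 in one operation, placing hydrogen on C4 and silicon on C5 in a temporary oxasilolane and fixing C4 from C7'. The precursor is an open chain with C2 and C3 from an auxiliary-controlled syn aldol, C7' from a catalytic ketone reduction, and three different silyl ethers on the C2 oxygen, the C9 oxygen and the phenol.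

Key step: step 11

Numbering: oxolane ring O1, C2 (bears the 4-hydroxyphenyl group), C3 (bears C9H2OAc), C4 (bears C7'), C5 (ring CH2); C7' is the exocyclic CH(OAc) carrying the 4-methoxyphenyl group. The target is (2R,3S,4R,7'S), with the C2 aryl, C9 and C7' substituents all-trans on the ring.

Assumption: in step 9 the planar, conjugated 4-methoxybenzoyl group is taken as the large substituent toward the oxazaborolidine and the twisted 2-alkylvinyl group as the small one; the (R)-catalyst follows from that.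

Remarks on the design:
- **Stereochemical check.** Precursor 19 and oxasilolane 20 carry the target configuration at C2, C3, C7' and, for 20, C4. The CIP label of C4 in 20 is S only because the silicon-bearing C5 outranks C7'; the spatial arrangement is that of 4R in the target. No descriptor needed correction.
- **Auxiliary.** The (R)-4-benzyl auxiliary is required for 2R,3S.
- **C9 protection.** C9–O carries TBDPS (not TBS), so that selective triethylsilyl removal and the alkoxide ring closure are clean.
- **Catalyst.** A neutral zerovalent platinum catalyst is used, because the C7'–O bond is benzylic to the anisyl ring and allylic and would ionise with an acidic platinum source.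
- **Ketone mask.** The C7' carbonyl is carried through the aldol as a methylene group, released later under neutral oxidative conditions, so that unmasking cannot endanger the C2 triethylsilyl ether.

Step 1
Reactants: 1 4-hydroxybenzaldehyde
Product: 2 4-(triisopropylsilyloxy)benzaldehyde
Conditions: TIPSCl, imidazole, DMF, rt
Reagents that add atoms: triisopropylsilyl chloride, CC(C)[Si](Cl)(C(C)C)C(C)C
Why: Imidazole-promoted O-silylation of the phenol (silyl ether formation) should give a base-stable aryl silyl ether and leave the aldehyde free for the aldol.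

Step 2
Reactants: 3 3-(4-methoxybenzoyl)propionic acid
Product: 4 4-(4-methoxyphenyl)pent-4-enoic acid
Conditions: Ph3PCH3Br, KOtBu, THF, 0 °C → rt; mildly acidic aqueous work-up (pH 4)
Reagents that add atoms: methyltriphenylphosphonium bromide, C[P+](c1ccccc1)(c1ccccc1)c1ccccc1.[Br-]
Why: Wittig methylenation with excess ylide on the potassium carboxylate should convert the aryl ketone into a 1,1-disubstituted alkene, which masks the C7' carbonyl through the enolisation and hydride steps without an acid-labile ketal.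

Step 3
Reactants: 4 4-(4-methoxyphenyl)pent-4-enoic acid; 5 (R)-4-benzyl-2-oxazolidinone
Product: 7 (R)-4-benzyl-3-[4-(4-methoxyphenyl)pent-4-enoyl]oxazolidin-2-one, via mixed pivalic anhydride 6 (not isolated)
Conditions: PivCl, Et3N, THF, −20 °C; then 5, LiCl, −20 °C → rt
Reagents that add atoms: pivaloyl chloride, CC(C)(C)C(=O)Cl (retained only in intermediate 6)
Why: N-Acylation of the oxazolidinone through the mixed pivalic anhydride (Et3N/LiCl protocol) is a standard entry to the acyl imide and should not touch the styrene-type alkene.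

Step 4
Reactants: 7 (R)-4-benzyl-3-[4-(4-methoxyphenyl)pent-4-enoyl]oxazolidin-2-one; 2 4-(triisopropylsilyloxy)benzaldehyde
Product: 9 (R)-4-benzyl-3-[(2R,3R)-3-hydroxy-2-[2-(4-methoxyphenyl)prop-2-en-1-yl]-3-[4-(triisopropylsilyloxy)phenyl]propanoyl]oxazolidin-2-one, via Z-boron enolate 8 (not isolated)
Conditions: Bu2BOTf, iPr2NEt, CH2Cl2, −78 → 0 °C; 2, −78 → 0 °C; pH 7 buffer, MeOH, 30% H2O2, 0 °C
Reagents that add atoms: dibutylboron trifluoromethanesulfonate, CCCCB(CCCC)OS(=O)(=O)C(F)(F)F (retained only in intermediate 8)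
Why: Evans syn aldol in which the Z-boron enolate reacts through a Zimmerman–Traxler chair on the face away from the benzyl group of the (R)-auxiliary, which should set C3 and C2 together as the syn pair in the absolute sense needed for 2R and the later 3S.

Step 5
Reactants: 9 aldol adduct
Product: 10 (1R,2S)-2-[2-(4-methoxyphenyl)prop-2-en-1-yl]-1-[4-(triisopropylsilyloxy)phenyl]propane-1,3-diol
Conditions: LiBH4, MeOH (1 equiv), THF, 0 °C
Reagents that add atoms: none
Why: Reductive removal of the auxiliary, in which LiBH4 reduces the imide carbonyl chemoselectively to the primary C9 alcohol, should leave the alkene, the aryl silyl ether and both stereocentres untouched.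

Step 6
Reactants: 10 diol
Product: 12 (2S,3R)-1-(tert-butyldiphenylsilyloxy)-2-[2-(4-methoxyphenyl)prop-2-en-1-yl]-3-(triethylsilyloxy)-3-[4-(triisopropylsilyloxy)phenyl]propane, via mono-TBDPS ether 11 (not isolated)
Conditions: TBDPSCl (1.05 equiv), imidazole, DMF, 0 °C; then TESCl, DMAP (cat.), rt
Reagents that add atoms: tert-butyl(chloro)diphenylsilane, CC(C)(C)[Si](Cl)(c1ccccc1)c1ccccc1; chlorotriethylsilane, CC[Si](Cl)(CC)CC
Why: Sequential silyl ether formation in one flask relies on sterics, the bulky TBDPSCl taking only the primary C9 hydroxyl before the small TESCl caps the secondary benzylic C2 hydroxyl.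

Step 7
Reactants: 12 bis-silyl ether alkene
Product: 13 (3S,4R)-3-[(tert-butyldiphenylsilyloxy)methyl]-1-(4-methoxyphenyl)-4-(triethylsilyloxy)-4-[4-(triisopropylsilyloxy)phenyl]butan-1-one
Conditions: OsO4 (cat.), NaIO4, 2,6-lutidine, dioxane/H2O, rt
Reagents that add atoms: osmium tetroxide, O=[Os](=O)(=O)=O; sodium periodate, [Na+].[O-][I](=O)(=O)=O (together the source of the ketone oxygen)
Why: Lemieux–Johnson oxidative cleavage (OsO4-catalysed dihydroxylation, periodate glycol fission, lutidine buffer) should unmask the C7' aryl ketone under neutral conditions that leave the three silyl ethers intact.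

Step 8
Reactants: 13 aryl ketone
Product: 16 (3S,4R)-3-[(tert-butyldiphenylsilyloxy)methyl]-1-(4-methoxyphenyl)-2-methylidene-4-(triethylsilyloxy)-4-[4-(triisopropylsilyloxy)phenyl]butan-1-one, via Mannich base 14 (not isolated), via methiodide 15 (not isolated)
Conditions: LiN(SiMe3)2, THF, −78 °C; Me2N=CH2+ I−, −78 °C → rt; MeI, CH2Cl2, rt; aq. NaHCO3, rt
Reagents that add atoms: N,N-dimethylmethyleneiminium iodide (Eschenmoser's salt), C=[N+](C)C.[I-]; iodomethane, CI (retained only in intermediate 15)
Why: Mannich reaction of the only possible lithium enolate (at C4) with Eschenmoser's salt, N-methylation and E1cB loss of trimethylamine should install the C4=C5 methylene group under base-only conditions, C3 being safe because deprotonation there gives no enolate.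

Step 9
Reactants: 16 enone
Product: 17 (1S,3S,4R)-3-[(tert-butyldiphenylsilyloxy)methyl]-1-(4-methoxyphenyl)-2-methylidene-4-(triethylsilyloxy)-4-[4-(triisopropylsilyloxy)phenyl]butan-1-ol
Conditions: (R)-Me-CBS [(R)-1-methyl-3,3-diphenyltetrahydro-1H,3H-pyrrolo[1,2-c][1,3,2]oxazaborole] (20 mol %), catecholborane, toluene, −78 °C
Reagents that add atoms: none
Why: Corey–Bakshi–Shibata reduction in which the ketone binds the oxazaborolidine boron anti to the planar 4-methoxybenzoyl group and hydride is delivered to the Re face through a six-membered transition state, which should set C7' as S under catalyst control and give only 1,2-reduction at this temperature.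

Step 10
Reactants: 17 allylic alcohol; 18 chlorodimethylsilane
Product: 19 hydrodimethylsilyl ether of 17 at the C7' oxygen, (1S,3S,4R)-configured
Conditions: Et3N, DMAP (cat.), CH2Cl2, 0 °C; filtered and used directly
Reagents that add atoms: none
Why: Silyl ether formation with the small chlorosilane and an amine base should place the Si–H tether on the C7' oxygen without affecting the other silyl ethers, the moisture-sensitive product being used at once.

Step 11
Reactants: 19 hydrodimethylsilyl ether
Product: 20 (4S,5S)-4-[(2S,3R)-1-(tert-butyldiphenylsilyloxy)-3-(triethylsilyloxy)-3-[4-(triisopropylsilyloxy)phenyl]propan-2-yl]-5-(4-methoxyphenyl)-2,2-dimethyl-1,2-oxasilolane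
Conditions: Pt2[(CH2=CHSiMe2)2O]3 (Karstedt's catalyst, zerovalent platinum, 1 mol % Pt), toluene, 40–60 °C
Reagents that add atoms: none
Why: Oxidative addition of the Si–H bond to zerovalent platinum gives a silyl platinum hydride held over C4=C5 by the two-atom O–Si tether, alkene insertion delivers hydrogen to C4, and C–Si reductive elimination at C5 closes the ring (Chalk–Harrod sequence). The closest known reaction type is the platinum-catalysed intramolecular hydrosilylation of hydrodimethylsilyl ethers of 2-substituted allylic alcohols, which after oxidation gives 2,3-syn 1,3-diols. The oxasilolane (Si, O, C7', C4, C5) closes in the 5-endo-trig mode, both alkene carbons lying inside the ring. The new stereocentre C4 is controlled by C7': in the cyclic transition state the C7'–H bond eclipses the C4–C3 bond to avoid A(1,2) strain between the anisyl group and the C3 branch, so hydrogen arrives on the tether face and the anisyl and C3 substituents end up cis on the ring, which is the 7',4-syn relation. The step needs face selectivity at C4 and no migration of the double bond; the short tether, the bulky C3 branch and a neutral, chloride-free catalyst that cannot ionise the benzylic and allylic C7'–O bond should secure both.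

Step 12
Reactants: 20 oxasilolane
Product: 21 (1S,2R,3S,4R)-3-[(tert-butyldiphenylsilyloxy)methyl]-2-(hydroxymethyl)-1-(4-methoxyphenyl)-4-(triethylsilyloxy)-4-[4-(triisopropylsilyloxy)phenyl]butan-1-ol
Conditions: 30% H2O2, KHCO3, THF/MeOH 1:1, 40 °C
Reagents that add atoms: hydrogen peroxide, OO
Why: Tamao–Kumada oxidation in which hydroperoxide adds to the alkoxy-activated silicon and C5 migrates from silicon to oxygen should turn C5–Si into C5–OH and free the C7' hydroxyl without touching a stereocentre, fluoride being omitted to spare the aryl silyl ether.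

Step 13
Reactants: 21 diol
Product: 22 C5 4-methylbenzenesulfonate of 21 (C7' hydroxyl free)
Conditions: TsCl (1.1 equiv), Et3N, DMAP (cat.), CH2Cl2, 0 °C
Reagents that add atoms: 4-methylbenzenesulfonyl chloride, Cc1ccc(S(=O)(=O)Cl)cc1
Why: Selective sulfonylation of the unhindered primary C5 hydroxyl over the hindered secondary benzylic C7' hydroxyl should turn C5 into the electrophile for ring closure.

Step 14
Reactants: 22 tosylate
Product: 24 (S)-[(3R,4S,5R)-4-[(tert-butyldiphenylsilyloxy)methyl]-5-[4-(triisopropylsilyloxy)phenyl]oxolan-3-yl](4-methoxyphenyl)methanol, via hydroxy tosylate 23 (not isolated)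
Conditions: HF·pyridine, pyridine, THF, 0 °C; then NaH (1.1 equiv), THF, 0 °C → rt
Reagents that add atoms: none
Why: Buffered HF·pyridine should cleave the triethylsilyl ether selectively, and one equivalent of NaH then triggers the intramolecular Williamson etherification, a 5-exo-tet attack of the C2 alkoxide on C5 that closes the oxolane ring without touching a stereocentre and outruns oxetane formation from the C7' hydroxyl.

Step 15
Reactants: 24 silylated oxolane
Product: 25 (S)-[(3R,4S,5R)-4-(hydroxymethyl)-5-(4-hydroxyphenyl)oxolan-3-yl](4-methoxyphenyl)methanol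
Conditions: Bu4NF, AcOH, THF, rt
Reagents that add atoms: none
Why: Fluoride-mediated desilylation should remove the TBDPS and aryl TIPS groups together, the acetic acid buffer keeping the liberated para-hydroxybenzyl ether from opening through a quinone methide.

Step 16
Reactants: 25 triol
Product: 26 triacetate of 25 (C7', C9 and phenol oxygens acetylated)
Conditions: Ac2O, pyridine, DMAP (cat.), CH2Cl2, rt
Reagents that add atoms: acetic anhydride, CC(=O)OC(C)=O
Why: Exhaustive acylation with Ac2O, pyridine and DMAP should esterify the primary, the secondary benzylic and the phenolic hydroxyl groups with retention at C7'.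

Step 17
Reactants: 26 triacetate
Product: 27 [(2R,3S,4R)-4-[(S)-acetoxy(4-methoxyphenyl)methyl]-2-(4-hydroxyphenyl)oxolan-3-yl]methyl acetate (CNP0231272.1)
Conditions: NH4OAc, MeOH/H2O 4:1, rt
Reagents that add atoms: none
Why: Chemoselective solvolysis of the aryl acetate should cleave only the phenolic ester, because phenoxide is a far better leaving group than an alkoxide, leaving the primary and secondary alkyl acetates in place.

Compound list
1 | 4-hydroxybenzaldehyde | O=Cc1ccc(O)cc1 | starting material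
2 | 4-(triisopropylsilyloxy)benzaldehyde | O=Cc1ccc(O[Si](C(C)C)(C(C)C)C(C)C)cc1 | intermediate
3 | 3-(4-methoxybenzoyl)propionic acid | COc1ccc(C(=O)CCC(=O)O)cc1 | starting material
4 | 4-(4-methoxyphenyl)pent-4-enoic acid | COc1ccc(C(=C)CCC(=O)O)cc1 | intermediate
5 | (R)-4-benzyl-2-oxazolidinone | O=C1N[C@H](Cc2ccccc2)CO1 | starting material
6 | mixed anhydride of 4 with pivalic acid | COc1ccc(C(=C)CCC(=O)OC(=O)C(C)(C)C)cc1 | intermediate (not isolated)
7 | (R)-4-benzyl-3-[4-(4-methoxyphenyl)pent-4-enoyl]oxazolidin-2-one | COc1ccc(C(=C)CCC(=O)N2[C@H](Cc3ccccc3)COC2=O)cc1 | intermediate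
8 | (Z)-dibutylboron enolate of 7 | CCCCB(CCCC)O/C(=C\CC(=C)c1ccc(OC)cc1)N1[C@H](Cc2ccccc2)COC1=O | intermediate (not isolated)
9 | (R)-4-benzyl-3-[(2R,3R)-3-hydroxy-2-[2-(4-methoxyphenyl)prop-2-en-1-yl]-3-[4-(triisopropylsilyloxy)phenyl]propanoyl]oxazolidin-2-one | COc1ccc(C(=C)C[C@@H](C(=O)N2[C@H](Cc3ccccc3)COC2=O)[C@@H](O)c2ccc(O[Si](C(C)C)(C(C)C)C(C)C)cc2)cc1 | intermediate
10 | (1R,2S)-2-[2-(4-methoxyphenyl)prop-2-en-1-yl]-1-[4-(triisopropylsilyloxy)phenyl]propane-1,3-diol | COc1ccc(C(=C)C[C@@H](CO)[C@@H](O)c2ccc(O[Si](C(C)C)(C(C)C)C(C)C)cc2)cc1 | intermediate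
11 | (1R,2S)-3-(tert-butyldiphenylsilyloxy)-2-[2-(4-methoxyphenyl)prop-2-en-1-yl]-1-[4-(triisopropylsilyloxy)phenyl]propan-1-ol | COc1ccc(C(=C)C[C@@H](CO[Si](c2ccccc2)(c2ccccc2)C(C)(C)C)[C@@H](O)c2ccc(O[Si](C(C)C)(C(C)C)C(C)C)cc2)cc1 | intermediate (not isolated)
12 | (2S,3R)-1-(tert-butyldiphenylsilyloxy)-2-[2-(4-methoxyphenyl)prop-2-en-1-yl]-3-(triethylsilyloxy)-3-[4-(triisopropylsilyloxy)phenyl]propane | COc1ccc(C(=C)C[C@@H](CO[Si](c2ccccc2)(c2ccccc2)C(C)(C)C)[C@@H](O[Si](CC)(CC)CC)c2ccc(O[Si](C(C)C)(C(C)C)C(C)C)cc2)cc1 | intermediate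
13 | (3S,4R)-3-[(tert-butyldiphenylsilyloxy)methyl]-1-(4-methoxyphenyl)-4-(triethylsilyloxy)-4-[4-(triisopropylsilyloxy)phenyl]butan-1-one | COc1ccc(C(=O)C[C@@H](CO[Si](c2ccccc2)(c2ccccc2)C(C)(C)C)[C@@H](O[Si](CC)(CC)CC)c2ccc(O[Si](C(C)C)(C(C)C)C(C)C)cc2)cc1 | intermediate
14 | 2-[(dimethylamino)methyl] derivative of 13 (Mannich base, mixture of epimers at the new C4 centre, 3S,4R elsewhere) | COc1ccc(C(=O)C(CN(C)C)[C@@H](CO[Si](c2ccccc2)(c2ccccc2)C(C)(C)C)[C@@H](O[Si](CC)(CC)CC)c2ccc(O[Si](C(C)C)(C(C)C)C(C)C)cc2)cc1 | intermediate (not isolated)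
15 | trimethylammonium iodide of 14 | COc1ccc(C(=O)C(C[N+](C)(C)C)[C@@H](CO[Si](c2ccccc2)(c2ccccc2)C(C)(C)C)[C@@H](O[Si](CC)(CC)CC)c2ccc(O[Si](C(C)C)(C(C)C)C(C)C)cc2)cc1.[I-] | intermediate (not isolated)
16 | (3S,4R)-3-[(tert-butyldiphenylsilyloxy)methyl]-1-(4-methoxyphenyl)-2-methylidene-4-(triethylsilyloxy)-4-[4-(triisopropylsilyloxy)phenyl]butan-1-one | COc1ccc(C(=O)C(=C)[C@@H](CO[Si](c2ccccc2)(c2ccccc2)C(C)(C)C)[C@@H](O[Si](CC)(CC)CC)c2ccc(O[Si](C(C)C)(C(C)C)C(C)C)cc2)cc1 | intermediate
17 | (1S,3S,4R)-3-[(tert-butyldiphenylsilyloxy)methyl]-1-(4-methoxyphenyl)-2-methylidene-4-(triethylsilyloxy)-4-[4-(triisopropylsilyloxy)phenyl]butan-1-ol | COc1ccc([C@@H](O)C(=C)[C@@H](CO[Si](c2ccccc2)(c2ccccc2)C(C)(C)C)[C@@H](O[Si](CC)(CC)CC)c2ccc(O[Si](C(C)C)(C(C)C)C(C)C)cc2)cc1 | intermediate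
18 | chlorodimethylsilane | C[SiH](C)Cl | starting material
19 | hydrodimethylsilyl ether of 17 at the C7' oxygen (1S,3S,4R; key-step precursor) | COc1ccc([C@@H](O[SiH](C)C)C(=C)[C@@H](CO[Si](c2ccccc2)(c2ccccc2)C(C)(C)C)[C@@H](O[Si](CC)(CC)CC)c2ccc(O[Si](C(C)C)(C(C)C)C(C)C)cc2)cc1 | intermediate
20 | (4S,5S)-4-[(2S,3R)-1-(tert-butyldiphenylsilyloxy)-3-(triethylsilyloxy)-3-[4-(triisopropylsilyloxy)phenyl]propan-2-yl]-5-(4-methoxyphenyl)-2,2-dimethyl-1,2-oxasilolane | COc1ccc([C@H]2O[Si](C)(C)C[C@H]2[C@@H](CO[Si](c3ccccc3)(c3ccccc3)C(C)(C)C)[C@@H](O[Si](CC)(CC)CC)c3ccc(O[Si](C(C)C)(C(C)C)C(C)C)cc3)cc1 | intermediate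
21 | (1S,2R,3S,4R)-3-[(tert-butyldiphenylsilyloxy)methyl]-2-(hydroxymethyl)-1-(4-methoxyphenyl)-4-(triethylsilyloxy)-4-[4-(triisopropylsilyloxy)phenyl]butan-1-ol | COc1ccc([C@@H](O)[C@@H](CO)[C@@H](CO[Si](c2ccccc2)(c2ccccc2)C(C)(C)C)[C@@H](O[Si](CC)(CC)CC)c2ccc(O[Si](C(C)C)(C(C)C)C(C)C)cc2)cc1 | intermediate
22 | C5 4-methylbenzenesulfonate of 21 | COc1ccc([C@@H](O)[C@@H](COS(=O)(=O)c2ccc(C)cc2)[C@@H](CO[Si](c2ccccc2)(c2ccccc2)C(C)(C)C)[C@@H](O[Si](CC)(CC)CC)c2ccc(O[Si](C(C)C)(C(C)C)C(C)C)cc2)cc1 | intermediate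
23 | hydroxy tosylate (22 without the triethylsilyl group, C2 hydroxyl free) | COc1ccc([C@@H](O)[C@@H](COS(=O)(=O)c2ccc(C)cc2)[C@@H](CO[Si](c2ccccc2)(c2ccccc2)C(C)(C)C)[C@@H](O)c2ccc(O[Si](C(C)C)(C(C)C)C(C)C)cc2)cc1 | intermediate (not isolated)
24 | (S)-[(3R,4S,5R)-4-[(tert-butyldiphenylsilyloxy)methyl]-5-[4-(triisopropylsilyloxy)phenyl]oxolan-3-yl](4-methoxyphenyl)methanol | COc1ccc([C@@H](O)[C@H]2CO[C@@H](c3ccc(O[Si](C(C)C)(C(C)C)C(C)C)cc3)[C@@H]2CO[Si](c3ccccc3)(c3ccccc3)C(C)(C)C)cc1 | intermediate
25 | (S)-[(3R,4S,5R)-4-(hydroxymethyl)-5-(4-hydroxyphenyl)oxolan-3-yl](4-methoxyphenyl)methanol | COc1ccc([C@@H](O)[C@H]2CO[C@@H](c3ccc(O)cc3)[C@@H]2CO)cc1 | intermediate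
26 | triacetate of 25 | COc1ccc([C@@H](OC(C)=O)[C@H]2CO[C@@H](c3ccc(OC(C)=O)cc3)[C@@H]2COC(C)=O)cc1 | intermediate
27 | [(2R,3S,4R)-4-[(S)-acetoxy(4-methoxyphenyl)methyl]-2-(4-hydroxyphenyl)oxolan-3-yl]methyl acetate (CNP0231272.1) | COc1ccc([C@@H](OC(C)=O)[C@H]2CO[C@@H](c3ccc(O)cc3)[C@@H]2COC(C)=O)cc1 | target

Total step count: 17. Longest linear sequence: 16 steps (steps 2 to 17, from 3 to 27); step 1 is a one-step side branch.

Steps most likely to fail

1. Step 11 (key step). Face selectivity at C4 may be insufficient if the C3 stereocentre opposes the control exerted by C7', or a platinum hydride may move the C4=C5 double bond toward C3 before ring closure. The fallback sets out from 17 and comes back at 25. The C7' hydroxyl of 17 is capped with TBSOTf and 2,6-lutidine to give the C7' tert-butyldimethylsilyl ether F1. Rhodium-catalysed hydroboration of F1 with catecholborane and RhCl(PPh3)3, which is known to favour the syn isomer for silyl-protected 2-substituted allylic alcohols where the uncatalysed reaction favours anti, followed by buffered H2O2 oxidation, should give the C5 primary alcohol F2. Tosylation gives the C5 tosylate F3, HF·pyridine removes the triethylsilyl group to give the hydroxy tosylate F4, NaH closes the oxolane to the C7' silyl ether F5, and Bu4NF/AcOH removes the three remaining silyl groups to rejoin the route at triol 25.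

2. Step 9. Facial selectivity may be poor or reversed if the twisted 2-alkylvinyl group, and not the aroyl group, behaves as the large substituent, or if the C3 stereocentre is mismatched with the catalyst. The fallback sets out from 16 and comes back at 17. Luche reduction (NaBH4, CeCl3·7H2O, MeOH/THF, −78 °C) should give 17 together with its C7' epimer F6. The diastereomers are separated by chromatography, and F6 is oxidised back to enone 16 with MnO2 and recycled, so that the C7' configuration rests on separation and recycling and not on catalyst control.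

3. Step 8. The Mannich reaction of the hindered, β-branched enolate may be sluggish, or the sensitive enone may be lost through conjugate addition of amine or iodide during the elimination. The fallback sets out from 13 and comes back at 16. The lithium enolate of 13 is hydroxymethylated with monomeric formaldehyde (aldol addition) to give the β-hydroxy ketone F7 as C4 epimers. MsCl and Et3N convert it to the mesylate F8, and DBU effects E1cB elimination to enone 16.

Further compounds
F1 | step 11 | C7' tert-butyldimethylsilyl ether of 17 | COc1ccc([C@@H](O[Si](C)(C)C(C)(C)C)C(=C)[C@@H](CO[Si](c2ccccc2)(c2ccccc2)C(C)(C)C)[C@@H](O[Si](CC)(CC)CC)c2ccc(O[Si](C(C)C)(C(C)C)C(C)C)cc2)cc1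
F2 | step 11 | C5 primary alcohol from syn hydroboration of F1 (C7' silyl ether of 21) | COc1ccc([C@@H](O[Si](C)(C)C(C)(C)C)[C@@H](CO)[C@@H](CO[Si](c2ccccc2)(c2ccccc2)C(C)(C)C)[C@@H](O[Si](CC)(CC)CC)c2ccc(O[Si](C(C)C)(C(C)C)C(C)C)cc2)cc1
F3 | step 11 | C5 4-methylbenzenesulfonate of F2 | COc1ccc([C@@H](O[Si](C)(C)C(C)(C)C)[C@@H](COS(=O)(=O)c2ccc(C)cc2)[C@@H](CO[Si](c2ccccc2)(c2ccccc2)C(C)(C)C)[C@@H](O[Si](CC)(CC)CC)c2ccc(O[Si](C(C)C)(C(C)C)C(C)C)cc2)cc1
F4 | step 11 | hydroxy tosylate from F3 (C2 hydroxyl free) | COc1ccc([C@@H](O[Si](C)(C)C(C)(C)C)[C@@H](COS(=O)(=O)c2ccc(C)cc2)[C@@H](CO[Si](c2ccccc2)(c2ccccc2)C(C)(C)C)[C@@H](O)c2ccc(O[Si](C(C)C)(C(C)C)C(C)C)cc2)cc1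
F5 | step 11 | C7' tert-butyldimethylsilyl ether of 24 | COc1ccc([C@@H](O[Si](C)(C)C(C)(C)C)[C@H]2CO[C@@H](c3ccc(O[Si](C(C)C)(C(C)C)C(C)C)cc3)[C@@H]2CO[Si](c3ccccc3)(c3ccccc3)C(C)(C)C)cc1
F6 | step 9 | C7' epimer of 17 (1R,3S,4R) | COc1ccc([C@H](O)C(=C)[C@@H](CO[Si](c2ccccc2)(c2ccccc2)C(C)(C)C)[C@@H](O[Si](CC)(CC)CC)c2ccc(O[Si](C(C)C)(C(C)C)C(C)C)cc2)cc1
F7 | step 8 | 2-(hydroxymethyl) derivative of 13 (C4 epimers) | COc1ccc(C(=O)C(CO)[C@@H](CO[Si](c2ccccc2)(c2ccccc2)C(C)(C)C)[C@@H](O[Si](CC)(CC)CC)c2ccc(O[Si](C(C)C)(C(C)C)C(C)C)cc2)cc1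
F8 | step 8 | methanesulfonate of F7 | COc1ccc(C(=O)C(COS(C)(=O)=O)[C@@H](CO[Si](c2ccccc2)(c2ccccc2)C(C)(C)C)[C@@H](O[Si](CC)(CC)CC)c2ccc(O[Si](C(C)C)(C(C)C)C(C)C)cc2)cc1
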